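**Strategy.** With the chain numbered C1 (benzylic carbon on the benzene ring) to C16 (CH2OH), everything rests on cutting the C7–C8 bond between the methyl-bearing sp2 carbon of the C6=C7 alkene and a plain methylene. The key step exploits this alkyl–alkenyl junction. Both carbons come as electrophiles: C8 as the α-carbon of a redox-active ester (one carbon is lost as CO2), C7 as an (E)-alkenyl iodide that already carries the arene, the C5 stereocentre and the C2=C3 alkene. A nickel-catalysed electroreductive decarboxylative alkenylation unites them in one operation with retention of the C6=C7 geometry; the precursor pair is fully silylated, so one fluoride step then gives the target.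

Key step: step 14

Assumption: but-2-ynal is taken as a commercial reagent (otherwise one MnO2 oxidation from but-2-yn-1-ol).
Assumption: the (S)-antipode of the phosphoric acid TRIP is taken to deliver the 4S alcohol in step 8, by analogy with aryl aldehydes; if the sense proves opposite (Mosher ester check), the (R)-catalyst is used.

Step 1
Reactants: 1 geranyl bromide; 2 ethyl acetate
Product: 4 ethyl (4E)-5,9-dimethyldeca-4,8-dienoate, via lithium enolate of ethyl acetate 3 (not isolated)
Conditions: LDA, THF, −78 °C; then 1, DMPU, −78 → −20 °C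
Reagents that add atoms: none
Why: SN2 alkylation of a lithium ester enolate by the primary allylic bromide at its unsubstituted carbon adds the two-carbon acid handle and leaves the E alkene untouched (enolate alkylation).

Step 2
Reactants: 4 ethyl (4E)-5,9-dimethyldeca-4,8-dienoate
Product: 5 ethyl (4E,8E)-10-hydroxy-5,9-dimethyldeca-4,8-dienoate
Conditions: SeO2 (cat.), t-BuOOH, salicylic acid (cat.), CH2Cl2, rt
Reagents that add atoms: selenium dioxide O=[Se]=O (catalytic oxygen carrier); tert-butyl hydroperoxide CC(C)(C)OO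
Why: SeO2 allylic oxidation (ene reaction, then [2,3]-sigmatropic shift) should attack the (E)-methyl group of the terminal, most accessible trisubstituted alkene and so give the (E)-allylic alcohol.

Step 3
Reactants: 5 ethyl (4E,8E)-10-hydroxy-5,9-dimethyldeca-4,8-dienoate
Product: 6 ethyl (4E,8E)-10-[(tert-butyldimethylsilyl)oxy]-5,9-dimethyldeca-4,8-dienoate
Conditions: TBSCl, imidazole, DMF, rt
Reagents that add atoms: tert-butyldimethylsilyl chloride CC(C)(C)[Si](C)(C)Cl
Why: Silylation of the primary allylic alcohol masks it so that only the carboxyl group is activated later (silyl ether protection).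

Step 4
Reactants: 6 ethyl (4E,8E)-10-[(tert-butyldimethylsilyl)oxy]-5,9-dimethyldeca-4,8-dienoate
Product: 7 (4E,8E)-10-[(tert-butyldimethylsilyl)oxy]-5,9-dimethyldeca-4,8-dienoic acid
Conditions: LiOH, THF/MeOH/H2O, rt; then cold dilute HCl to pH 4
Reagents that add atoms: lithium hydroxide [Li+].[OH-]
Why: Saponification cleaves the unhindered ethyl ester under conditions that a primary silyl ether tolerates.

Step 5
Reactants: 7 (4E,8E)-10-[(tert-butyldimethylsilyl)oxy]-5,9-dimethyldeca-4,8-dienoic acid
Product: 8 1,3-dioxoisoindolin-2-yl (4E,8E)-10-[(tert-butyldimethylsilyl)oxy]-5,9-dimethyldeca-4,8-dienoate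
Conditions: N-hydroxyphthalimide, DIC, DMAP (cat.), CH2Cl2, rt
Reagents that add atoms: N-hydroxyphthalimide O=C1N(O)C(=O)c2ccccc12
Why: Carbodiimide-mediated esterification (Steglich type) turns the acid into the N-acyloxyphthalimide that accepts one electron and fragments in step 14.

Step 6
Reactants: 9 2-bromo-6-methylphenol
Product: 11 2-bromo-6-methylbenzene-1,4-diol, via 2-bromo-6-methyl-1,4-benzoquinone 10 (not isolated)
Conditions: (KSO3)2NO, KH2PO4, acetone/H2O, 0 °C → rt; then aq. Na2S2O4
Reagents that add atoms: potassium nitrosodisulfonate [K+].[K+].[O]N(S(=O)(=O)[O-])S(=O)(=O)[O-]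
Why: Teuber oxidation of a phenol with a free para position gives the para-quinone, which dithionite reduces in the same flask to the hydroquinone with the bromine ortho to the flanked hydroxyl.

Step 7
Reactants: 11 2-bromo-6-methylbenzene-1,4-diol
Product: 12 1-bromo-2,5-bis[(tert-butyldimethylsilyl)oxy]-3-methylbenzene
Conditions: TBSCl, imidazole, DMF, 40 °C
Reagents that add atoms: tert-butyldimethylsilyl chloride CC(C)(C)[Si](C)(C)Cl
Why: Double silylation protects the oxidation-prone hydroquinone with groups that fluoride removes at the end.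

Step 8
Reactants: 13 but-2-ynal; 14 allenylboronic acid pinacol ester
Product: 16 (4S)-hepta-1,5-diyn-4-ol, via O-boryl ether of the alcohol 15 (not isolated)
Conditions: (S)-TRIP (5 mol%), 4 Å MS, toluene, −20 °C; aqueous work-up
Reagents that add atoms: none
Why: Chiral phosphoric acid-catalysed allenylboration (propargylation through a six-membered SE2' transition state) should set the C5 stereocentre by catalyst control, the phosphate binding the boronate oxygen and the formyl hydrogen so that one aldehyde face is shielded by the 2,4,6-triisopropylphenyl groups.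

Step 9
Reactants: 16 (4S)-hepta-1,5-diyn-4-ol
Product: 17 (4S)-4-[(tert-butyldimethylsilyl)oxy]hepta-1,5-diyne
Conditions: TBSCl, imidazole, DMF, rt
Reagents that add atoms: tert-butyldimethylsilyl chloride CC(C)(C)[Si](C)(C)Cl
Why: Silyl protection of the propargylic alcohol removes the acidic proton before the organoaluminium and organolithium steps.

Step 10
Reactants: 17 (4S)-4-[(tert-butyldimethylsilyl)oxy]hepta-1,5-diyne
Product: 20 (2E,5S)-5-[(tert-butyldimethylsilyl)oxy]-3-methyloct-2-en-6-yn-1-ol, via alkenyldimethylalane 18 (not isolated), via lithium alkenylalanate 19 (not isolated)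
Conditions: Me3Al, Cp2ZrCl2 (25 mol%), CH2Cl2, 0 °C → rt; then n-BuLi, THF, −78 °C; (CH2O)n, −78 °C → rt; Rochelle salt work-up
Reagents that add atoms: trimethylaluminium C[Al](C)C; formaldehyde (as paraformaldehyde) C=O
Why: Negishi zirconium-catalysed carboalumination adds methyl and aluminium syn across the terminal alkyne only (methyl to the inner carbon), and the derived alanate is hydroxymethylated with retention, which fixes the 2E trisubstituted alkene.

Step 11
Reactants: 20 (2E,5S)-5-[(tert-butyldimethylsilyl)oxy]-3-methyloct-2-en-6-yn-1-ol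
Product: 21 (2E,5S)-1-bromo-5-[(tert-butyldimethylsilyl)oxy]-3-methyloct-2-en-6-yne
Conditions: CBr4, PPh3, CH2Cl2, 0 °C
Reagents that add atoms: carbon tetrabromide BrC(Br)(Br)Br
Why: The Appel reaction converts the primary allylic alcohol into the bromide under neutral conditions without allylic transposition.

Step 12
Reactants: 12 1-bromo-2,5-bis[(tert-butyldimethylsilyl)oxy]-3-methylbenzene; 21 (2E,5S)-1-bromo-5-[(tert-butyldimethylsilyl)oxy]-3-methyloct-2-en-6-yne
Product: 24 (2E,5S)-1-{2,5-bis[(tert-butyldimethylsilyl)oxy]-3-methylphenyl}-5-[(tert-butyldimethylsilyl)oxy]-3-methyloct-2-en-6-yne, via aryllithium 22 (not isolated), via arylcopper 23 (not isolated)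
Conditions: 12, t-BuLi (2 equiv), Et2O, −78 °C; CuBr·SMe2, −78 → −40 °C; then 21, THF, −40 → 0 °C
Reagents that add atoms: none
Why: Bromine–lithium exchange, transmetalation to copper and SN2 displacement of the primary allylic bromide should join the arene to C1, since the fully substituted γ-carbon disfavours SN2' attack and the alkene geometry is not touched.

Step 13
Reactants: 24 (2E,5S)-1-{2,5-bis[(tert-butyldimethylsilyl)oxy]-3-methylphenyl}-5-[(tert-butyldimethylsilyl)oxy]-3-methyloct-2-en-6-yne
Product: 26 (2E,4S,6E)-8-{2,5-bis[(tert-butyldimethylsilyl)oxy]-3-methylphenyl}-4-[(tert-butyldimethylsilyl)oxy]-2-iodo-6-methylocta-2,6-diene, via alkenylzirconocene chloride 25 (not isolated)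
Conditions: Cp2Zr(H)Cl (2.5 equiv), THF, rt → 40 °C; then I2, 0 °C
Reagents that add atoms: iodine II
Why: Syn hydrozirconation of the methyl alkyne, equilibrated with excess reagent, should place zirconium on the less hindered methyl-bearing carbon away from the branched silyloxy carbon, and iodinolysis with retention gives the (E)-iodide with iodine trans to C5.

Step 14
Reactants: 8 1,3-dioxoisoindolin-2-yl (4E,8E)-10-[(tert-butyldimethylsilyl)oxy]-5,9-dimethyldeca-4,8-dienoate; 26 (2E,4S,6E)-8-{2,5-bis[(tert-butyldimethylsilyl)oxy]-3-methylphenyl}-4-[(tert-butyldimethylsilyl)oxy]-2-iodo-6-methylocta-2,6-diene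
Product: 27 (2E,5S,6E,10E,14E)-1-{2,5-bis[(tert-butyldimethylsilyl)oxy]-3-methylphenyl}-5,16-bis[(tert-butyldimethylsilyl)oxy]-3,7,11,15-tetramethylhexadeca-2,6,10,14-tetraene
Conditions: NiCl2·6H2O (20 mol%), 2,2'-bipyridine (20 mol%), AgNO3 (0.3 equiv), DMF, Mg anode, RVC cathode, undivided cell, constant current, rt
Reagents that add atoms: none
Why: Cathodic reduction keeps a bipyridine–nickel catalyst low-valent so that it inserts into the C–I bond of 26 with retention, while one-electron reduction of 8 (at the silver-coated cathode or by low-valent nickel) expels phthalimide anion and CO2 and leaves the primary C8 radical; capture of this radical by the alkenyl–nickel species and reductive elimination from trivalent nickel form C7–C8. The closest known reaction type is the nickel-electrocatalytic decarboxylative alkenylation of redox-active esters with alkenyl iodides, a cross-electrophile coupling, applied here to an α-methyl alkenyl iodide. No ring is closed and no stereocentre is created: C5 is a spectator and the C6=C7 geometry is inherited from 26. The step needs cross-coupling over homo-coupling, which is secured because the two electrophiles are activated by different elementary steps (two-electron oxidative addition against one-electron fragmentation). It also needs radical capture to outrun reversible 3-exo closure of the C8 radical onto C10=C11, which a high nickel loading and a low current density favour. The iodine of 26 is cis only to hydrogen, so the C5 silyl ether should not block oxidative addition.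

Step 15
Reactants: 27 (2E,5S,6E,10E,14E)-1-{2,5-bis[(tert-butyldimethylsilyl)oxy]-3-methylphenyl}-5,16-bis[(tert-butyldimethylsilyl)oxy]-3,7,11,15-tetramethylhexadeca-2,6,10,14-tetraene
Product: 28 2-[(2E,5S,6E,10E,14E)-5,16-dihydroxy-3,7,11,15-tetramethylhexadeca-2,6,10,14-tetraen-1-yl]-6-methylbenzene-1,4-diol (CNP0151872.1)
Conditions: TBAF, AcOH, degassed THF, 0 °C → rt, under Ar
Reagents that add atoms: none
Why: Buffered fluoride cleaves the two aryl and two allylic silyl ethers in one operation without acid that could ionise the C5 allylic alcohol and without free base that would promote air oxidation of the hydroquinone.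

**Compound list**

1 | geranyl bromide, (2E)-1-bromo-3,7-dimethylocta-2,6-diene | CC(C)=CCC/C(C)=C/CBr | starting material
2 | ethyl acetate | CCOC(C)=O | starting material
3 | lithium enolate of ethyl acetate (lithium 1-ethoxyethenolate) | [Li+].[O-]C(=C)OCC | intermediate (not isolated)
4 | ethyl (4E)-5,9-dimethyldeca-4,8-dienoate | CC(C)=CCC/C(C)=C/CCC(=O)OCC | intermediate
5 | ethyl (4E,8E)-10-hydroxy-5,9-dimethyldeca-4,8-dienoate | C/C(=C\CC/C(C)=C/CCC(=O)OCC)CO | intermediate
6 | ethyl (4E,8E)-10-[(tert-butyldimethylsilyl)oxy]-5,9-dimethyldeca-4,8-dienoate | C/C(=C\CC/C(C)=C/CCC(=O)OCC)CO[Si](C)(C)C(C)(C)C | intermediate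
7 | (4E,8E)-10-[(tert-butyldimethylsilyl)oxy]-5,9-dimethyldeca-4,8-dienoic acid | C/C(=C\CC/C(C)=C/CCC(=O)O)CO[Si](C)(C)C(C)(C)C | intermediate
8 | 1,3-dioxoisoindolin-2-yl (4E,8E)-10-[(tert-butyldimethylsilyl)oxy]-5,9-dimethyldeca-4,8-dienoate (redox-active ester) | C/C(=C\CC/C(C)=C/CCC(=O)ON1C(=O)c2ccccc2C1=O)CO[Si](C)(C)C(C)(C)C | intermediate
9 | 2-bromo-6-methylphenol | Cc1cccc(Br)c1O | starting material
10 | 2-bromo-6-methyl-1,4-benzoquinone | CC1=CC(=O)C=C(Br)C1=O | intermediate (not isolated)
11 | 2-bromo-6-methylbenzene-1,4-diol | Cc1cc(O)cc(Br)c1O | intermediate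
12 | 1-bromo-2,5-bis[(tert-butyldimethylsilyl)oxy]-3-methylbenzene | Cc1cc(O[Si](C)(C)C(C)(C)C)cc(Br)c1O[Si](C)(C)C(C)(C)C | intermediate
13 | but-2-ynal | CC#CC=O | starting material
14 | allenylboronic acid pinacol ester, 4,4,5,5-tetramethyl-2-(propa-1,2-dien-1-yl)-1,3,2-dioxaborolane | C=C=CB1OC(C)(C)C(C)(C)O1 | starting material
15 | 2-[(4S)-hepta-1,5-diyn-4-yloxy]-4,4,5,5-tetramethyl-1,3,2-dioxaborolane | CC#C[C@@H](OB1OC(C)(C)C(C)(C)O1)CC#C | intermediate (not isolated)
16 | (4S)-hepta-1,5-diyn-4-ol | CC#C[C@@H](O)CC#C | intermediate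
17 | (4S)-4-[(tert-butyldimethylsilyl)oxy]hepta-1,5-diyne | CC#C[C@@H](O[Si](C)(C)C(C)(C)C)CC#C | intermediate
18 | {(1E,4S)-4-[(tert-butyldimethylsilyl)oxy]-2-methylhept-1-en-5-yn-1-yl}dimethylalane | CC#C[C@@H](O[Si](C)(C)C(C)(C)C)C/C(C)=C/[Al](C)C | intermediate (not isolated)
19 | lithium butyl{(1E,4S)-4-[(tert-butyldimethylsilyl)oxy]-2-methylhept-1-en-5-yn-1-yl}dimethylaluminate | CC#C[C@@H](O[Si](C)(C)C(C)(C)C)C/C(C)=C/[Al-](C)(C)CCCC.[Li+] | intermediate (not isolated)
20 | (2E,5S)-5-[(tert-butyldimethylsilyl)oxy]-3-methyloct-2-en-6-yn-1-ol | CC#C[C@@H](O[Si](C)(C)C(C)(C)C)C/C(C)=C/CO | intermediate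
21 | (2E,5S)-1-bromo-5-[(tert-butyldimethylsilyl)oxy]-3-methyloct-2-en-6-yne | CC#C[C@@H](O[Si](C)(C)C(C)(C)C)C/C(C)=C/CBr | intermediate
22 | {2,5-bis[(tert-butyldimethylsilyl)oxy]-3-methylphenyl}lithium | Cc1cc(O[Si](C)(C)C(C)(C)C)cc([Li])c1O[Si](C)(C)C(C)(C)C | intermediate (not isolated)
23 | {2,5-bis[(tert-butyldimethylsilyl)oxy]-3-methylphenyl}copper | Cc1cc(O[Si](C)(C)C(C)(C)C)cc([Cu])c1O[Si](C)(C)C(C)(C)C | intermediate (not isolated)
24 | (2E,5S)-1-{2,5-bis[(tert-butyldimethylsilyl)oxy]-3-methylphenyl}-5-[(tert-butyldimethylsilyl)oxy]-3-methyloct-2-en-6-yne | CC#C[C@@H](O[Si](C)(C)C(C)(C)C)C/C(C)=C/Cc1cc(O[Si](C)(C)C(C)(C)C)cc(C)c1O[Si](C)(C)C(C)(C)C | intermediate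
25 | chlorobis(cyclopentadienyl){(2E,4S,6E)-8-{2,5-bis[(tert-butyldimethylsilyl)oxy]-3-methylphenyl}-4-[(tert-butyldimethylsilyl)oxy]-6-methylocta-2,6-dien-2-yl}zirconium | Cl[Zr](C1C=CC=C1)(C1C=CC=C1)/C(C)=C/[C@@H](O[Si](C)(C)C(C)(C)C)C/C(C)=C/Cc1cc(O[Si](C)(C)C(C)(C)C)cc(C)c1O[Si](C)(C)C(C)(C)C | intermediate (not isolated)
26 | (2E,4S,6E)-8-{2,5-bis[(tert-butyldimethylsilyl)oxy]-3-methylphenyl}-4-[(tert-butyldimethylsilyl)oxy]-2-iodo-6-methylocta-2,6-diene | I/C(C)=C/[C@@H](O[Si](C)(C)C(C)(C)C)C/C(C)=C/Cc1cc(O[Si](C)(C)C(C)(C)C)cc(C)c1O[Si](C)(C)C(C)(C)C | intermediate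
27 | (2E,5S,6E,10E,14E)-1-{2,5-bis[(tert-butyldimethylsilyl)oxy]-3-methylphenyl}-5,16-bis[(tert-butyldimethylsilyl)oxy]-3,7,11,15-tetramethylhexadeca-2,6,10,14-tetraene | C/C(=C\CC/C(C)=C/CC/C(C)=C/[C@@H](O[Si](C)(C)C(C)(C)C)C/C(C)=C/Cc1cc(O[Si](C)(C)C(C)(C)C)cc(C)c1O[Si](C)(C)C(C)(C)C)CO[Si](C)(C)C(C)(C)C | intermediate
28 | 2-[(2E,5S,6E,10E,14E)-5,16-dihydroxy-3,7,11,15-tetramethylhexadeca-2,6,10,14-tetraen-1-yl]-6-methylbenzene-1,4-diol | C/C(=C\CC/C(C)=C/CC/C(C)=C/[C@@H](O)C/C(C)=C/Cc1cc(O)cc(C)c1O)CO | target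

**Step count.** Total: 15 steps. Longest linear sequence: 8 steps (steps 8–15, from but-2-ynal).

**Steps most likely to fail**

1. Step 14 (key step). Oxidative addition into the α-methyl alkenyl iodide may be slow, so that both partners are reduced or dimerised at the cathode instead of cross-coupling. A slowly captured C8 radical may also add reversibly to the C10=C11 bond (3-exo closure and reopening), which would erode the geometry of that alkene. The fallback sets out from acid 7, uses iodide 26 unchanged and comes back at 27. Acid 7 is esterified with 2-mercaptopyridine N-oxide (DCC, CH2Cl2, in the dark) to 2-thioxopyridin-1(2H)-yl (4E,8E)-10-[(tert-butyldimethylsilyl)oxy]-5,9-dimethyldeca-4,8-dienoate F1. Irradiation of F1 with iodoform (Barton decarboxylative iodination, where iodine-atom transfer at high iodoform concentration should be much faster than the 3-exo closure) gives tert-butyl{[(2E,6E)-9-iodo-2,6-dimethylnona-2,6-dien-1-yl]oxy}dimethylsilane F2. Iodine–lithium exchange (t-BuLi, Et2O, −78 °C) followed by ZnCl2 gives {(3E,7E)-9-[(tert-butyldimethylsilyl)oxy]-4,8-dimethylnona-3,7-dien-1-yl}zinc chloride F3. Negishi coupling of F3 with 26 (Pd(PPh3)4, THF, rt) forms the same C7–C8 bond by a two-electron pathway, with retention at C7 and no free radical at C8.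

2. Step 8. Facial discrimination may be poor for the slim, rod-like alkynyl aldehyde, and an uncatalysed background allenylboration may compete, so that the C5 centre is formed with low enantiomeric purity. The fallback sets out from but-2-ynal 13 and comes back at silyl ether 17. A titanium-enolate acetate aldol addition of (4R)-3-acetyl-4-benzyl-1,3-thiazolidine-2-thione to 13 (TiCl4, i-Pr2NEt, CH2Cl2, −78 °C) gives 1-[(4R)-4-benzyl-2-thioxo-1,3-thiazolidin-3-yl]-(3S)-3-hydroxyhex-4-yn-1-one F4; the auxiliary antipode is chosen so that the 3S adduct is the major diastereomer, and the minor one is removed by chromatography. Silylation (TBSOTf, 2,6-lutidine) gives 1-[(4R)-4-benzyl-2-thioxo-1,3-thiazolidin-3-yl]-(3S)-3-[(tert-butyldimethylsilyl)oxy]hex-4-yn-1-one F5. DIBAL-H at −78 °C releases the auxiliary and gives (3S)-3-[(tert-butyldimethylsilyl)oxy]hex-4-ynal F6. Ohira–Bestmann homologation (dimethyl (1-diazo-2-oxopropyl)phosphonate, K2CO3, MeOH) converts F6 into the terminal alkyne 17.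

3. Step 12. In the ortho-lithiated aryl silyl ether the silyl group may migrate from oxygen to carbon before transmetalation, and the arylcopper may attack the substituted allyl terminus or couple sluggishly next to the bulky silyl ether. The fallback sets out from aryl bromide 12, uses bromide 21 unchanged and comes back at 24. Miyaura borylation of 12 (B2pin2, Pd(dppf)Cl2, KOAc, dioxane, 80 °C) gives 2-{2,5-bis[(tert-butyldimethylsilyl)oxy]-3-methylphenyl}-4,4,5,5-tetramethyl-1,3,2-dioxaborolane F7, in which no carbanion sits next to the silyl ether. Suzuki–Miyaura allyl–aryl coupling of F7 with 21 (Pd(PPh3)4, K3PO4, THF/H2O, 40 °C) should form the same aryl–C1 bond at the less substituted allyl terminus.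

**Further compounds**

F1 | step 14 | 2-thioxopyridin-1(2H)-yl (4E,8E)-10-[(tert-butyldimethylsilyl)oxy]-5,9-dimethyldeca-4,8-dienoate | C/C(=C\CC/C(C)=C/CCC(=O)ON1C=CC=CC1=S)CO[Si](C)(C)C(C)(C)C
F2 | step 14 | tert-butyl{[(2E,6E)-9-iodo-2,6-dimethylnona-2,6-dien-1-yl]oxy}dimethylsilane | C/C(=C\CC/C(C)=C/CCI)CO[Si](C)(C)C(C)(C)C
F3 | step 14 | {(3E,7E)-9-[(tert-butyldimethylsilyl)oxy]-4,8-dimethylnona-3,7-dien-1-yl}zinc chloride | C/C(=C\CC/C(C)=C/CC[Zn]Cl)CO[Si](C)(C)C(C)(C)C
F4 | step 8 | 1-[(4R)-4-benzyl-2-thioxo-1,3-thiazolidin-3-yl]-(3S)-3-hydroxyhex-4-yn-1-one | CC#C[C@@H](O)CC(=O)N1[C@H](Cc2ccccc2)CSC1=S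
F5 | step 8 | 1-[(4R)-4-benzyl-2-thioxo-1,3-thiazolidin-3-yl]-(3S)-3-[(tert-butyldimethylsilyl)oxy]hex-4-yn-1-one | CC#C[C@@H](O[Si](C)(C)C(C)(C)C)CC(=O)N1[C@H](Cc2ccccc2)CSC1=S
F6 | step 8 | (3S)-3-[(tert-butyldimethylsilyl)oxy]hex-4-ynal | CC#C[C@@H](O[Si](C)(C)C(C)(C)C)CC=O
F7 | step 12 | 2-{2,5-bis[(tert-butyldimethylsilyl)oxy]-3-methylphenyl}-4,4,5,5-tetramethyl-1,3,2-dioxaborolane | Cc1cc(O[Si](C)(C)C(C)(C)C)cc(B2OC(C)(C)C(C)(C)O2)c1O[Si](C)(C)C(C)(C)C
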